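**Plan**
- **Feature used.** Numbering: C7 is the benzylic carbinol carbon on the guaiacyl ring, C8 is the methine whose ether O goes to C4' of the syringyl ring, and C9 is the CH2OH carbon. The pair C7(OH)–C8(OAr), with only a one-carbon arm (C9) on C8, is the retron of a γ-aryloxyallylboron addition to an aromatic aldehyde.
- **Cuts.** (i) Unmask the ketone, the phenol and the primary OH. (ii) C9H2OH comes from a vinyl group, with one helper carbon. (iii) C7–C8 gives O-silyl vanillin and an (E)-γ-aryloxyallyl pinacolboronate. (iv) The allylboronate comes from an (E)-alkenylboronate, and that from an aryl propargyl ether. (v) O–C8 gives acetosyringone and propargyl bromide.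
- **Forward order.** Propargylate acetosyringone. A hypervalent-iodine oxidation then creates the CH2OH group and masks the ketone as a dimethyl ketal in one operation. Silylation and hydroboration follow, then the one-flask double-bond shift and allylboration with the aldehyde, then excision of the helper carbon, then global unmasking.
- **Stereochemistry.** No ring is formed. Both stereocentres arise in the fragment union. The E geometry of the allylboronate gives the anti (erythro) relation through a chair, and the chiral phosphoric acid selects the aldehyde face, giving 7R,8S.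

Key step: step 6

Assumption: the sense of induction of TRIP is taken from allyl and (E)-crotyl pinacolboronates with aromatic aldehydes, where the (R)-acid delivers the allyl group to the Re face. The γ-aryloxy reagent is assumed to follow this, so the (S)-acid is used to reach the Si face.

Abbreviations: TBS = tert-butyldimethylsilyl; TES = triethylsilyl; pin = pinacolato; Ar* = 4-[2-(TBSO)-1,1-dimethoxyethyl]-2,6-dimethoxyphenyl (masked syringyl unit, bound through C1 to the ether oxygen); (S)-TRIP = (S)-3,3'-bis(2,4,6-triisopropylphenyl)-1,1'-binaphthyl-2,2'-diyl hydrogen phosphate.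

**Step 1**
Reactants: 1 acetosyringone [1-(4-hydroxy-3,5-dimethoxyphenyl)ethan-1-one]; 2 propargyl bromide
Product: 3 1-[3,5-dimethoxy-4-(prop-2-yn-1-yloxy)phenyl]ethan-1-one
Conditions: K2CO3, DMF, 50 °C
Reagents that add atoms: none
Why: Williamson ether synthesis, in which the para-acyl phenoxide attacks the unhindered propargylic bromide by SN2 despite its two ortho methoxy groups; the three propargyl carbons become C8, C9 and the helper carbon.

**Step 2**
Reactants: 3 1-[3,5-dimethoxy-4-(prop-2-yn-1-yloxy)phenyl]ethan-1-one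
Product: 4 2-[3,5-dimethoxy-4-(prop-2-yn-1-yloxy)phenyl]-2,2-dimethoxyethan-1-ol
Conditions: PhI(OAc)2 (1.2 equiv), KOH (5 equiv), MeOH, 0 °C to rt [PhI(OMe)2 formed in the flask]
Reagents that add atoms: methanol CO
Why: Moriarty oxidation of an aryl methyl ketone, in which the enolate attacks PhI(OMe)2, methoxide adds to the carbonyl and expels PhI to give a methoxy-oxirane that methanol opens at the benzylic carbon, so the CH2OH group and the ketone mask arise together while the aryl ethers and the terminal alkyne are inert to basic I(III).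

**Step 3**
Reactants: 4 2-[3,5-dimethoxy-4-(prop-2-yn-1-yloxy)phenyl]-2,2-dimethoxyethan-1-ol
Product: 5 TBS ether of 4 (Ar*–O–CH2–C≡CH)
Conditions: TBSCl, imidazole, DMF, rt
Reagents that add atoms: tert-butyldimethylsilyl chloride CC(C)(C)[Si](C)(C)Cl
Why: Standard imidazole-promoted silylation of a primary alcohol under mildly basic conditions that leave the acid-labile ketal untouched.

**Step 4**
Reactants: 5 TBS ether of 4
Product: 6 (E)-3-(Ar*-oxy)prop-1-en-1-ylboronic acid pinacol ester
Conditions: HBpin (1.3 equiv), Cp2ZrHCl (10 mol %), Et3N (10 mol %), neat, 60 °C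
Reagents that add atoms: pinacolborane CC1(C)OBOC1(C)C
Why: Zirconocene-hydride-catalysed syn hydroboration of a terminal alkyne (hydrozirconation, then transfer to boron) places boron on the terminal carbon and gives the E alkenylboronate, as known for aryl propargyl ethers, with ketal and silyl ether inert and Et3N keeping the medium non-acidic.

**Step 5**
Reactants: 7 vanillin
Product: 8 4-(tert-butyldimethylsilyloxy)-3-methoxybenzaldehyde
Conditions: TBSCl, imidazole, CH2Cl2, rt
Reagents that add atoms: tert-butyldimethylsilyl chloride CC(C)(C)[Si](C)(C)Cl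
Why: Standard phenol silylation, which removes the acidic OH and keeps the aldehyde electrophilic enough for the allylboration.

**Step 6**
Reactants: 6 (E)-3-(Ar*-oxy)prop-1-en-1-ylboronic acid pinacol ester; 8 4-(tert-butyldimethylsilyloxy)-3-methoxybenzaldehyde
Product: 11 (1R,2S)-1-[4-(TBSO)-3-methoxyphenyl]-2-(Ar*-oxy)but-3-en-1-ol, via E-allylboronate 9 (not isolated), via pinacol borate 10 (not isolated)
Conditions: [Ir(cod)(PPh2Me)2]PF6 (3 mol %, pre-activated with H2, then Ar purge), CH2Cl2, rt; then 8, (S)-TRIP (10 mol %), 4 Å MS, toluene, −30 to 0 °C; aq NaHCO3 work-up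
Reagents that add atoms: none
Why: The hydrogen-activated cationic iridium complex shifts the C=C of 6 by a metal-hydride 1,3-hydrogen transposition from the boron-bearing position into conjugation with the ether oxygen, kinetically as the E enol ether, to give allylboronate 9, whose γ-carbon (future C8) then attacks the formyl carbon of 8 (future C7) through a closed six-membered chair in which the B–O and C–C bonds form together (type I allylboration, Zimmerman–Traxler), giving borate 10 and, after hydrolysis, 11. The closest known reaction types are the iridium-catalysed isomerisation of 3-silyloxyprop-1-enylboronates to (E)-γ-silyloxyallylboronates, the one-flask iridium/chiral phosphoric acid conversion of 1-alkenylboronates and aldehydes into anti homoallylic alcohols, and the phosphoric-acid-catalysed anti-alkoxyallylboration of aldehydes with (E)-γ-alkoxyallyl pinacolboronates. No ring of the product is closed; the only cycle is the transient chair. The relative configuration follows from the E geometry of 9, which puts the aryloxy group and the aryl group of 8 both equatorial and so sets C7–OH and C8–OAr anti (erythro). The absolute configuration comes from (S)-TRIP, which binds the pseudoaxial pinacol oxygen through its P–OH and the formyl hydrogen through its P=O and leaves only the Si face of 8 open, so C7 becomes R and the chair relays this to C8 as S. The step needs E over Z geometry (kinetic trans preference of this catalyst, reinforced by the bulky 2,6-dimethoxyaryl group), catalysed over background addition and no onward migration of the new vinyl group (both secured by adding 8 and the acid only after the isomerisation and running the addition cold, where pinacol allylboronates are inert without acid and the iridium hydride is sluggish toward the branched allylic ether), and no competing electrophile or proton source (the ketone is a ketal and every OH is silylated).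

**Step 7**
Reactants: 11 (1R,2S)-1-[4-(TBSO)-3-methoxyphenyl]-2-(Ar*-oxy)but-3-en-1-ol
Product: 13 (1R,2S)-1-[4-(TBSO)-3-methoxyphenyl]-2-(Ar*-oxy)propane-1,3-diol, via aldehyde 12 (not isolated)
Conditions: OsO4 (2 mol %), NaIO4 (4 equiv), 2,6-lutidine (2 equiv), dioxane–H2O 3:1, rt; extractive work-up, then NaBH4, THF–MeOH, 0 °C
Reagents that add atoms: osmium tetroxide O=[Os](=O)(=O)=O; sodium periodate [Na+].[O-]I(=O)(=O)=O (the C9 oxygen is delivered by OsO4, which periodate regenerates)
Why: Lemieux–Johnson cleavage of the only alkene followed by borohydride reduction removes the helper carbon and turns the vinyl CH into C9H2OH, with lutidine keeping the medium near neutral so that the ketal survives and aldehyde 12 is reduced before it can epimerise at C8 or undergo retro-aldol cleavage; neither stereocentre is touched.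

**Step 8**
Reactants: 13 (1R,2S)-1-[4-(TBSO)-3-methoxyphenyl]-2-(Ar*-oxy)propane-1,3-diol
Product: 15 1-{4-[(1R,2S)-1,3-dihydroxy-1-(4-hydroxy-3-methoxyphenyl)propan-2-yl]oxy-3,5-dimethoxyphenyl}-2-hydroxyethan-1-one (target), via desilylated ketal 14 (not isolated)
Conditions: TBAF (2.5 equiv), THF, 0 °C; then 1 M aq HCl to pH 1–2, 0 °C to rt, short contact; NaHCO3 quench
Reagents that add atoms: water O
Why: Fluoride cleaves both silyl ethers while the ketal stays in place, and brief dilute acid then hydrolyses the very labile aryl dimethyl ketal to the ketone faster than the C7 carbinol can ionise, so C7 and C8 are kept.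

**Compound list**
1 | acetosyringone | CC(=O)c1cc(OC)c(O)c(OC)c1 | starting material
2 | propargyl bromide | C#CCBr | starting material
3 | 1-[3,5-dimethoxy-4-(prop-2-yn-1-yloxy)phenyl]ethan-1-one | CC(=O)c1cc(OC)c(OCC#C)c(OC)c1 | intermediate
4 | 2-[3,5-dimethoxy-4-(prop-2-yn-1-yloxy)phenyl]-2,2-dimethoxyethan-1-ol | OCC(OC)(OC)c1cc(OC)c(OCC#C)c(OC)c1 | intermediate
5 | TBS ether of 4 | CC(C)(C)[Si](C)(C)OCC(OC)(OC)c1cc(OC)c(OCC#C)c(OC)c1 | intermediate
6 | (E)-3-(Ar*-oxy)prop-1-en-1-ylboronic acid pinacol ester | CC(C)(C)[Si](C)(C)OCC(OC)(OC)c1cc(OC)c(OC/C=C/B2OC(C)(C)C(C)(C)O2)c(OC)c1 | intermediate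
7 | vanillin | COc1cc(C=O)ccc1O | starting material
8 | 4-(tert-butyldimethylsilyloxy)-3-methoxybenzaldehyde | COc1cc(C=O)ccc1O[Si](C)(C)C(C)(C)C | intermediate
9 | (E)-3-(Ar*-oxy)prop-2-en-1-ylboronic acid pinacol ester (E-γ-aryloxyallylboronate) | CC(C)(C)[Si](C)(C)OCC(OC)(OC)c1cc(OC)c(O/C=C/CB2OC(C)(C)C(C)(C)O2)c(OC)c1 | intermediate
10 | O-Bpin borate of 11 (1R,2S) | COc1cc([C@@H](OB2OC(C)(C)C(C)(C)O2)[C@H](C=C)Oc2c(OC)cc(C(OC)(OC)CO[Si](C)(C)C(C)(C)C)cc2OC)ccc1O[Si](C)(C)C(C)(C)C | intermediate
11 | (1R,2S)-1-[4-(TBSO)-3-methoxyphenyl]-2-(Ar*-oxy)but-3-en-1-ol | COc1cc([C@@H](O)[C@H](C=C)Oc2c(OC)cc(C(OC)(OC)CO[Si](C)(C)C(C)(C)C)cc2OC)ccc1O[Si](C)(C)C(C)(C)C | intermediate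
12 | (2R,3R)-3-[4-(TBSO)-3-methoxyphenyl]-2-(Ar*-oxy)-3-hydroxypropanal | COc1cc([C@@H](O)[C@H](C=O)Oc2c(OC)cc(C(OC)(OC)CO[Si](C)(C)C(C)(C)C)cc2OC)ccc1O[Si](C)(C)C(C)(C)C | intermediate
13 | (1R,2S)-1-[4-(TBSO)-3-methoxyphenyl]-2-(Ar*-oxy)propane-1,3-diol | COc1cc([C@@H](O)[C@H](CO)Oc2c(OC)cc(C(OC)(OC)CO[Si](C)(C)C(C)(C)C)cc2OC)ccc1O[Si](C)(C)C(C)(C)C | intermediate
14 | (1R,2S)-1-(4-hydroxy-3-methoxyphenyl)-2-[4-(2-hydroxy-1,1-dimethoxyethyl)-2,6-dimethoxyphenoxy]propane-1,3-diol | COc1cc([C@@H](O)[C@H](CO)Oc2c(OC)cc(C(OC)(OC)CO)cc2OC)ccc1O | intermediate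
15 | 1-{4-[(1R,2S)-1,3-dihydroxy-1-(4-hydroxy-3-methoxyphenyl)propan-2-yl]oxy-3,5-dimethoxyphenyl}-2-hydroxyethan-1-one | COc1cc([C@@H](O)[C@H](CO)Oc2c(OC)cc(C(=O)CO)cc2OC)ccc1O | target

Total step count: 8. Longest linear sequence: 7 (steps 1, 2, 3, 4, 6, 7, 8).

**Steps most likely to fail**

**Step 6.**
- What may go wrong: the double-bond shift may stop short or lose its E preference. The new vinyl group may migrate onward into conjugation with the ether oxygen, which would erase C8. Facial selectivity may drop because of the bulky γ-aryloxy group.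
- Fallback: an auxiliary-controlled syn aldol for the same C7–C8 bond, followed by inversion at C7. It sets out from 1 and 8 and returns at 13.
- 1 is O-alkylated with methyl bromoacetate (K2CO3, acetone) to methyl 2-(4-acetyl-2,6-dimethoxyphenoxy)acetate F1.
- PhI(OAc)2/KOH/MeOH followed by water installs the hydroxy ketal and saponifies the ester, giving 2-[4-(2-hydroxy-1,1-dimethoxyethyl)-2,6-dimethoxyphenoxy]acetic acid F2, which is freed at pH 4–5 and 0 °C.
- TBSCl/imidazole with a K2CO3/aq MeOH work-up gives the O-TBS acid F3.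
- PivCl/Et3N converts F3 into the mixed pivalic anhydride F4, which acylates lithiated (R)-4-benzyloxazolidin-2-one to the N-(aryloxyacetyl)oxazolidinone F5.
- Bu2BOTf/i-Pr2NEt and then 8 (Evans syn aldol through the Z boron enolate and a chair) should give the (2R,3S)-syn adduct F6.
- Mitsunobu esterification (4-nitrobenzoic acid, PPh3, DIAD) inverts C7 to the (2R,3R)-4-nitrobenzoate F7.
- LiBH4 in THF–MeOH reduces imide and ester together and gives 13.

**Step 7.**
- What may go wrong: epimerisation at C8 or retro-aldol cleavage while the free β-hydroxy aldehyde is present. The ketal may be lost early in the aqueous periodate medium, after which borohydride would reduce the ketone. The electron-rich rings may suffer oxidative attack.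
- Fallback: cap the carbinol, then cleave without water and reduce in the same flask, so that no free β-hydroxy aldehyde builds up. It sets out from 11 and returns at 14.
- TESCl/imidazole gives the C7 triethylsilyl ether of 11 F8.
- O3 in CH2Cl2–MeOH at −78 °C to an indicator end point, followed by NaBH4 in the same flask, gives the C7-O-TES primary alcohol F9.
- In the fluoride stage of step 8 all three silyl groups are cleaved, which gives 14.

**Step 8.**
- What may go wrong: ionisation of the C7 carbinol (p-hydroxybenzyl cation or quinone methide) during the acid stage would scramble C7.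
- Fallback: reverse the order of the unmaskings and isolate in between. Acid then meets the molecule while the phenol is still silylated and less donating, and the phenol is freed last under buffered conditions. It sets out from 13 and returns at 15.
- AcOH–THF–H2O (3:1:1) at rt hydrolyses the ketal and the primary silyl ether but not the aryl silyl ether, giving the aryl-O-TBS keto triol F10.
- TBAF buffered with AcOH (1:1) in THF at 0 °C then gives 15.

**Further compounds**
F1 | step 6 | methyl 2-(4-acetyl-2,6-dimethoxyphenoxy)acetate | COC(=O)COc1c(OC)cc(C(C)=O)cc1OC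
F2 | step 6 | 2-[4-(2-hydroxy-1,1-dimethoxyethyl)-2,6-dimethoxyphenoxy]acetic acid | OCC(OC)(OC)c1cc(OC)c(OCC(=O)O)c(OC)c1
F3 | step 6 | 2-(Ar*-oxy)acetic acid (O-TBS acid) | CC(C)(C)[Si](C)(C)OCC(OC)(OC)c1cc(OC)c(OCC(=O)O)c(OC)c1
F4 | step 6 | mixed anhydride of F3 and pivalic acid | CC(C)(C)C(=O)OC(=O)COc1c(OC)cc(C(OC)(OC)CO[Si](C)(C)C(C)(C)C)cc1OC
F5 | step 6 | (R)-4-benzyl-3-[2-(Ar*-oxy)acetyl]oxazolidin-2-one | CC(C)(C)[Si](C)(C)OCC(OC)(OC)c1cc(OC)c(OCC(=O)N2C(=O)OC[C@H]2Cc2ccccc2)c(OC)c1
F6 | step 6 | (R)-4-benzyl-3-{(2R,3S)-2-(Ar*-oxy)-3-hydroxy-3-[4-(TBSO)-3-methoxyphenyl]propanoyl}oxazolidin-2-one | COc1cc([C@H](O)[C@H](C(=O)N2C(=O)OC[C@H]2Cc2ccccc2)Oc2c(OC)cc(C(OC)(OC)CO[Si](C)(C)C(C)(C)C)cc2OC)ccc1O[Si](C)(C)C(C)(C)C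
F7 | step 6 | (2R,3R)-4-nitrobenzoate obtained from F6 with inversion at C7 | COc1cc([C@@H](OC(=O)c2ccc([N+](=O)[O-])cc2)[C@H](C(=O)N2C(=O)OC[C@H]2Cc2ccccc2)Oc2c(OC)cc(C(OC)(OC)CO[Si](C)(C)C(C)(C)C)cc2OC)ccc1O[Si](C)(C)C(C)(C)C
F8 | step 7 | C7 triethylsilyl ether of 11 | COc1cc([C@@H](O[Si](CC)(CC)CC)[C@H](C=C)Oc2c(OC)cc(C(OC)(OC)CO[Si](C)(C)C(C)(C)C)cc2OC)ccc1O[Si](C)(C)C(C)(C)C
F9 | step 7 | C7 triethylsilyl ether of 13 | COc1cc([C@@H](O[Si](CC)(CC)CC)[C@H](CO)Oc2c(OC)cc(C(OC)(OC)CO[Si](C)(C)C(C)(C)C)cc2OC)ccc1O[Si](C)(C)C(C)(C)C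
F10 | step 8 | aryl O-TBS ether of 15 | COc1cc([C@@H](O)[C@H](CO)Oc2c(OC)cc(C(=O)CO)cc2OC)ccc1O[Si](C)(C)C(C)(C)C
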